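All runs stem from a simulated flask for an exercise, and the scatter is random.

The meeting opened with an easy subtraction. The first speaker took the impurity from the free catalyst, one for one, because the impurity is charged in less and so is the limiting reagent of that loss. This leaves 0.850 mM of working catalyst in violet, 1.05 mM in oak and 1.85 mM in alder.

The meeting had these flasks and runs before it:

| setting | violet | amber | oak | alder |
|---|---|---|---|---|
| left-handed substrate | 0.50 M | 0.50 M | 0.50 M | 0.50 M |
| right-handed substrate | 0.50 M | 0.50 M | 0.50 M | 0.50 M |
| coupling partner | 1.25 M | 1.25 M | 1.25 M | 1.25 M |
| free catalyst | 1 mM | 1.7 mM | 1.2 mM | 2.0 mM |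
| racemization catalyst | 3.2 mM | 3.2 mM | 3.2 mM | 3.2 mM |
| impurity | 0.15 mM | 0.15 mM | 0.15 mM | 0.15 mM |
| remark | run made earlier | run made earlier |  |  |
| time |  |  | 80 min | 80 min |

| run | time / min | right-handed substrate / % | left-handed substrate / % |
|---|---|---|---|
| violet | 4.00 | 49.0 | 38.8 |
| violet | 10.0 | 46.3 | 28.6 |
| violet | 20.0 | 42.5 | 18.6 |
| violet | 30.0 | 40.0 | 13.5 |
| violet | 40.0 | 37.4 | 9.8 |
| violet | 60.0 | 33.9 | 6.9 |
| amber | 5.00 | 47.4 | 28.6 |
| amber | 8.00 | 45.5 | 21.8 |
| amber | 12.0 | 43.4 | 16.5 |
| amber | 20.0 | 39.2 | 10.7 |
| amber | 30.0 | 36.3 | 7.1 |
| amber | 60.0 | 29.7 | 2.9 |

(readings scatter by 0.3 percentage points)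

- free catalyst is single-handed; left-handed substrate and right-handed substrate are mirror images of each other, charged as a racemate, each of them at the stated concentration
- the numbers in the tables scatter by 0.3 percentage points (one standard deviation)
- an excess is below zero if the other one leads

- the flask that ends with the higher excess of right-handed substrate over left-handed substrate among what is left of the two, or "neither" when 2 percentage points or less lies between them (oak / alder / neither)
- excess of right-handed substrate over left-handed substrate among what is left of the two at the end, oak
- excess of right-handed substrate over left-handed substrate among what is left of the two at the end, alder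

The second speaker read the fall of left-handed substrate between the first two readings as 0.0508 min⁻¹ in violet and 0.0905 min⁻¹ in amber. That is a ratio of 1.78, against 1.82 for working catalyst and 1.70 for the catalyst charged. The speaker added that a scatter of 0.3 percentage points could not part these two.

The third speaker proposed one clock for the flasks: plain time multiplied by the flask's working catalyst and divided by violet's. This gives oak 98.8 min, its violet-equivalent time, and alder 174 min. Violet's last reading stands at 60.0 min on this clock and amber's at 109 min, with excesses of 66.2 % and 82.2 %. A fourth speaker objected that racemization keeps plain minutes, and the objection stood.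

These minutes still commit to a straight line between those readings, which gives oak 78.8 %. Alder lies past amber on the clock, so they put alder above 82.2 %, which is clear of oak by more than the margin.

The forecast also chose alder, with 73 % for oak and 82 % for alder, holding that “the catalyst apparently fades or is inhibited”. It parts from these minutes on oak by 5.8 points.

The scheme behind the readings was then shown:

    left-handed substrate + racemization catalyst ⇌ right-handed substrate + racemization catalyst, rate k1*[racemization catalyst]*[left-handed substrate] forward; the back reaction follows from the equilibrium constant (k = 0.320 M⁻¹ s⁻¹)
    2 racemization catalyst → spent catalyst B (k = 0.490 M⁻¹ s⁻¹)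
    coupling partner + free catalyst + left-handed substrate → free catalyst + left-handed product (k = 1.20 M⁻² s⁻¹)
    coupling partner → decomposition product (k = 1.20 × 10⁻⁶ s⁻¹)
    free catalyst + impurity → spent catalyst A (k = 1700 M⁻¹ s⁻¹)
    coupling partner + free catalyst + right-handed substrate → free catalyst + right-handed product (k = 0.0120 M⁻² s⁻¹)

Oak ended at 78.6 % and alder at 87.7 %, so alder leads. At 80.0 min, free catalyst in oak stood at 87.5 % of its charge, beside spent catalyst A at 12.5 %. The same clock, applied to the neighbour that is alder with 5.00 mM of free catalyst, reads 456 min, and the excess of right-handed substrate in that neighbour ends at 95.0 %.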